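**Retrosynthetic overview**

1. Iridal 25 ⇐ allylic triol 24 (MnO2) ⇐ seco-aldehyde 21 (LiAlH4: CHO → C3 carbinol, CH2OTs → C27 methyl).
2. Key disconnection: 21 ⇐ epoxy tosylate 19 in one flask. Epoxide-triggered cation–olefin closure of C6–C11 onto the olefin of a preformed A ring is followed by Grob/retro-Prins scission of that ring at C2–C3, giving the C3 aldehyde and the Z C2=C7 olefin.
3. 19 ⇐ tetrasubstituted allylic alcohol 17 (Sharpless epoxidation sets C10/C11) ⇐ B-alkyl Suzuki coupling of A-ring diene 7 with vinyl iodide 15.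
4. 7 ⇐ 2-methylcyclohexane-1,3-dione 1 (hydroxymethylation, CBS desymmetrisation); 15 ⇐ farnesyl bromide 9 + propyne 8 (ynoate, syn-carbocupration/iodination).
5. Ring order: the A ring (cyclohexene from 1) is present from the start; the carbocycle of iridal (B ring) is closed in step 12; the A ring is opened in the same step.

Assumptions: atoms carry iridal (squalene-type) numbers (C1 = CHO, C3 = CH2OH, ring = C6–C11, C25/C26/C27 = methyls on C2/C11/C10); the presumed biosynthesis is read as epoxide-triggered C6–C11 closure in an A/B bicycle followed by Grob-type C2–C3 scission of ring A; (2E,6E)-farnesyl bromide is bought.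

**Route**

Step 1
Reactants: 1 2-methylcyclohexane-1,3-dione
Product: 2 2-(hydroxymethyl)-2-methylcyclohexane-1,3-dione
Conditions: 37% aq. HCHO (1.5 equiv), NaHCO3 (cat.), H2O/THF, rt
Reagents that add atoms: formaldehyde, C=O
Why: Crossed aldol (hydroxymethylation) of the acidic 2-alkyl-1,3-dione with non-enolisable formaldehyde builds the quaternary carbon (future C2 with C1 and C25); the product is still achiral because the two carbonyls are enantiotopic.

Step 2
Reactants: 2 2-(hydroxymethyl)-2-methylcyclohexane-1,3-dione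
Product: 4 (2R,3R)-3-hydroxy-2-(hydroxymethyl)-2-methylcyclohexan-1-one, via catechol borate 3 (not isolated)
Conditions: catecholborane (1.05 equiv), toluene, 0 °C → rt; then (S)-Me-CBS (20 mol %), catecholborane (1.5 equiv), −78 → −40 °C; MeOH, pH 7 buffer
Reagents that add atoms: none
Why: Corey–Bakshi–Shibata desymmetrising reduction: the primary OH is first masked as a hydride-free catechol borate, then the (S)-oxazaborolidine reduces the one enantiotopic carbonyl whose catalyst-preferred face is anti to the bulky CH2OBcat group, giving the 3R carbinol cis to CH2OH and thereby fixing C2 as R.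

Step 3
Reactants: 4 (2R,3R)-3-hydroxy-2-(hydroxymethyl)-2-methylcyclohexan-1-one
Product: 5 (2R,3R)-2-methyl-3-(triethylsilyloxy)-2-[(triethylsilyloxy)methyl]cyclohexan-1-one
Conditions: TESCl (2.5 equiv), imidazole, DMAP (cat.), DMF, 0 °C → rt
Reagents that add atoms: chlorotriethylsilane, CC[Si](Cl)(CC)CC
Why: Silyl ether formation protects both hydroxyls under non-basic conditions (no retro-aldol); the C3 silyl ether later serves as the electron-pushing group of the fragmentation.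

Step 4
Reactants: 5 (2R,3R)-2-methyl-3-(triethylsilyloxy)-2-[(triethylsilyloxy)methyl]cyclohexan-1-one
Product: 6 (5R,6R)-6-methyl-5-(triethylsilyloxy)-6-[(triethylsilyloxy)methyl]cyclohex-1-en-1-yl trifluoromethanesulfonate
Conditions: KHMDS, THF, −78 °C; PhNTf2, −78 → 0 °C
Reagents that add atoms: N-phenylbis(trifluoromethanesulfonimide), O=S(=O)(N(c1ccccc1)S(=O)(=O)C(F)(F)F)C(F)(F)F
Why: Enol triflate formation is regiospecific because the other α-carbon is quaternary, which places the ring-A olefin at C6=C7.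

Step 5
Reactants: 6 (5R,6R)-6-methyl-5-(triethylsilyloxy)-6-[(triethylsilyloxy)methyl]cyclohex-1-en-1-yl trifluoromethanesulfonate
Product: 7 triethyl{[(1R,6R)-2-ethenyl-1-methyl-6-(triethylsilyloxy)cyclohex-2-en-1-yl]methoxy}silane
Conditions: tributyl(vinyl)stannane, Pd(PPh3)4 (5 mol %), LiCl, THF, 65 °C
Reagents that add atoms: tributyl(vinyl)stannane, C=C[Sn](CCCC)(CCCC)CCCC
Why: Stille coupling of the enol triflate installs the vinyl group that becomes C8–C9.

Step 6
Reactants: 8 propyne; 9 (2E,6E)-farnesyl bromide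
Product: 12 ethyl (6E,10E)-7,11,15-trimethylhexadeca-6,10,14-trien-2-ynoate, via 1,3-dilithiopropyne 10 (not isolated), via lithium acetylide 11 (not isolated)
Conditions: 8, n-BuLi (2 equiv per propyne), TMEDA, Et2O/hexane, −78 °C → rt; 9, THF, −78 → 0 °C; then ClCO2Et, −78 °C → rt
Reagents that add atoms: ethyl chloroformate, CCOC(Cl)=O
Why: The propargylic carbanion of the propyne dianion displaces the allylic bromide by SN2 (olefin geometry kept), and the remaining acetylide is C-acylated by the chloroformate.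

Step 7
Reactants: 12 ethyl (6E,10E)-7,11,15-trimethylhexadeca-6,10,14-trien-2-ynoate
Product: 14 ethyl (2E,6E,10E)-2-iodo-3,7,11,15-tetramethylhexadeca-2,6,10,14-tetraenoate, via vinylcuprate 13 (not isolated)
Conditions: Me2CuLi (from MeLi and CuI; 1.2 equiv), THF, −78 °C; then I2, −78 °C
Reagents that add atoms: lithium dimethylcuprate, [Li+].C[Cu-]C; iodine, II
Why: Syn-carbocupration (conjugate addition) of the ynoate followed by iodinolysis with retention puts the new methyl (C26) cis to iodine, which fixes the geometry of the future C10=C11 olefin.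

Step 8
Reactants: 14 ethyl (2E,6E,10E)-2-iodo-3,7,11,15-tetramethylhexadeca-2,6,10,14-tetraenoate
Product: 15 (2E,6E,10E)-2-iodo-3,7,11,15-tetramethylhexadeca-2,6,10,14-tetraen-1-ol
Conditions: DIBAL-H (2.5 equiv), CH2Cl2, −78 → 0 °C; Rochelle salt
Reagents that add atoms: none
Why: 1,2-Reduction of the ester by DIBAL-H gives the allylic alcohol that will direct the epoxidation; the vinyl iodide and olefin geometry are untouched.

Step 9
Reactants: 7 triethyl{[(1R,6R)-2-ethenyl-1-methyl-6-(triethylsilyloxy)cyclohex-2-en-1-yl]methoxy}silane; 15 (2E,6E,10E)-2-iodo-3,7,11,15-tetramethylhexadeca-2,6,10,14-tetraen-1-ol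
Product: 17 (2Z,6E,10E)-3,7,11,15-tetramethyl-2-{2-[(5R,6R)-6-methyl-5-(triethylsilyloxy)-6-[(triethylsilyloxy)methyl]cyclohex-1-en-1-yl]ethyl}hexadeca-2,6,10,14-tetraen-1-ol, via alkylborane 16 (not isolated)
Conditions: 7, 9-BBN (1.2 equiv), THF, 0 °C → rt; then 15, PdCl2(dppf) (5 mol %), AsPh3, Cs2CO3, DMF/H2O, rt → 40 °C
Reagents that add atoms: none
Why: 9-BBN hydroborates only the terminal vinyl group (anti-Markovnikov), and B-alkyl Suzuki–Miyaura coupling with the vinyl iodide proceeds with retention, so C9 ends cis to C26 and C12 cis to the CH2OH (2Z).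

Step 10
Reactants: 17 (2Z,6E,10E)-3,7,11,15-tetramethyl-2-{2-[(5R,6R)-6-methyl-5-(triethylsilyloxy)-6-[(triethylsilyloxy)methyl]cyclohex-1-en-1-yl]ethyl}hexadeca-2,6,10,14-tetraen-1-ol
Product: 18 [(2R,3S)-3-methyl-2-{2-[(5R,6R)-6-methyl-5-(triethylsilyloxy)-6-[(triethylsilyloxy)methyl]cyclohex-1-en-1-yl]ethyl}-3-[(3E,7E)-4,8,12-trimethyltrideca-3,7,11-trien-1-yl]oxiran-2-yl]methanol
Conditions: Ti(OiPr)4 (1.0 equiv), D-(−)-diethyl tartrate (1.2 equiv), t-BuOOH (2 equiv), 4 Å MS, CH2Cl2, −25 °C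
Reagents that add atoms: tert-butyl hydroperoxide, CC(C)(C)OO
Why: Katsuki–Sharpless asymmetric epoxidation touches only the allylic-alcohol olefin among five; D-(−)-tartrate delivers oxygen to the face that gives the (2R,3S)-epoxide (the sense known for nerol-type substrates), setting C10 and, after inversion in step 12, C11.

Step 11
Reactants: 18 [(2R,3S)-3-methyl-2-{2-[(5R,6R)-6-methyl-5-(triethylsilyloxy)-6-[(triethylsilyloxy)methyl]cyclohex-1-en-1-yl]ethyl}-3-[(3E,7E)-4,8,12-trimethyltrideca-3,7,11-trien-1-yl]oxiran-2-yl]methanol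
Product: 19 [(2R,3S)-3-methyl-2-{2-[(5R,6R)-6-methyl-5-(triethylsilyloxy)-6-[(triethylsilyloxy)methyl]cyclohex-1-en-1-yl]ethyl}-3-[(3E,7E)-4,8,12-trimethyltrideca-3,7,11-trien-1-yl]oxiran-2-yl]methyl 4-methylbenzenesulfonate
Conditions: TsCl, Et3N, DMAP (cat.), CH2Cl2, 0 °C
Reagents that add atoms: p-toluenesulfonyl chloride, Cc1ccc(cc1)S(Cl)(=O)=O
Why: Sulfonylation of the only free (primary) hydroxyl prepares C27 for reduction to methyl, and its electron-withdrawing effect steers epoxide ionisation to C11.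

Step 12
Reactants: 19 [(2R,3S)-3-methyl-2-{2-[(5R,6R)-6-methyl-5-(triethylsilyloxy)-6-[(triethylsilyloxy)methyl]cyclohex-1-en-1-yl]ethyl}-3-[(3E,7E)-4,8,12-trimethyltrideca-3,7,11-trien-1-yl]oxiran-2-yl]methyl 4-methylbenzenesulfonate
Product: 21 3-[(1R,2S,3S,6Z)-3-hydroxy-2-methyl-3-(tosyloxymethyl)-6-[1-(triethylsilyloxy)propan-2-ylidene]-2-[(3E,7E)-4,8,12-trimethyltrideca-3,7,11-trien-1-yl]cyclohexyl]propanal, via bicyclic carbocation 20 (not isolated)
Conditions: MeAlCl2 (1.2 equiv), CH2Cl2, −78 °C, 15 min; quench at −78 °C with Et3N then aq. Rochelle salt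
Reagents that add atoms: none
Why: Proposed new method: MeAlCl2 ionises the epoxide at C11 (C10 is deactivated by CH2OTs) and the ring-A olefin attacks through C6 in a chair transition state, anti to the C–O bond and on the face opposite the pseudoaxial CH2OTES group (sets C6 as R, inverts C11, keeps C10); the resulting C7 cation has no further olefin to add to and undergoes Grob/retro-Prins scission of C2–C3, pushed by the C3 silyl ether oxygen with chloride from the aluminate taking Et3Si+, and least-motion cleavage leaves the axial CH2OTES cis to C6 (Z olefin); the closest known chemistry is the Corey-type MeAlCl2 epoxy-olefin cyclisation combined with the Lewis-acid Grob fragmentation of γ-oxy carbocations (the ring-opening half of carbonyl–olefin metathesis).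

Step 13
Reactants: 21 3-[(1R,2S,3S,6Z)-3-hydroxy-2-methyl-3-(tosyloxymethyl)-6-[1-(triethylsilyloxy)propan-2-ylidene]-2-[(3E,7E)-4,8,12-trimethyltrideca-3,7,11-trien-1-yl]cyclohexyl]propanal
Product: 24 3-[(1R,2S,3S,6Z)-3-hydroxy-6-(1-hydroxypropan-2-ylidene)-2,3-dimethyl-2-[(3E,7E)-4,8,12-trimethyltrideca-3,7,11-trien-1-yl]cyclohexyl]propan-1-ol, via spiro-epoxide 22 (not isolated), via TES ether 23 (not isolated)
Conditions: LiAlH4 (4 equiv), THF, 0 °C → rt; then 1 M aq. HCl, 0 °C, 30 min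
Reagents that add atoms: none
Why: Hydride reduces the aldehyde; the C10 alkoxide displaces the neighbouring tosylate to a spiro-epoxide that hydride opens at CH2 (C27 becomes methyl, C10–O bond and configuration untouched); the acidic quench hydrolyses the primary allylic TES ether.

Step 14
Reactants: 24 3-[(1R,2S,3S,6Z)-3-hydroxy-6-(1-hydroxypropan-2-ylidene)-2,3-dimethyl-2-[(3E,7E)-4,8,12-trimethyltrideca-3,7,11-trien-1-yl]cyclohexyl]propan-1-ol
Product: 25 iridal, (2Z)-2-[(2R,3S,4S)-4-hydroxy-2-(3-hydroxypropyl)-3,4-dimethyl-3-[(3E,7E)-4,8,12-trimethyltrideca-3,7,11-trienyl]cyclohexylidene]propanal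
Conditions: activated MnO2 (20 equiv), CH2Cl2, rt
Reagents that add atoms: none
Why: MnO2 oxidises only the allylic primary alcohol (C1) to the enal, leaving the saturated primary and the tertiary alcohols and the olefin geometry unchanged.

**Compound list**

1 | 2-methylcyclohexane-1,3-dione | CC1C(=O)CCCC1=O | starting material
2 | 2-(hydroxymethyl)-2-methylcyclohexane-1,3-dione | CC1(CO)C(=O)CCCC1=O | intermediate
3 | 2-[(1,3,2-benzodioxaborol-2-yloxy)methyl]-2-methylcyclohexane-1,3-dione (catechol borate of 2) | CC1(COB2Oc3ccccc3O2)C(=O)CCCC1=O | intermediate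
4 | (2R,3R)-3-hydroxy-2-(hydroxymethyl)-2-methylcyclohexan-1-one (OH cis to CH2OH) | O=C1CCC[C@@H](O)[C@@]1(C)CO | intermediate
5 | (2R,3R)-2-methyl-3-(triethylsilyloxy)-2-[(triethylsilyloxy)methyl]cyclohexan-1-one | O=C1CCC[C@@H](O[Si](CC)(CC)CC)[C@@]1(C)CO[Si](CC)(CC)CC | intermediate
6 | (5R,6R)-6-methyl-5-(triethylsilyloxy)-6-[(triethylsilyloxy)methyl]cyclohex-1-en-1-yl trifluoromethanesulfonate | O=S(=O)(OC1=CCC[C@@H](O[Si](CC)(CC)CC)[C@@]1(C)CO[Si](CC)(CC)CC)C(F)(F)F | intermediate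
7 | triethyl{[(1R,6R)-2-ethenyl-1-methyl-6-(triethylsilyloxy)cyclohex-2-en-1-yl]methoxy}silane | C=CC1=CCC[C@@H](O[Si](CC)(CC)CC)[C@@]1(C)CO[Si](CC)(CC)CC | intermediate
8 | propyne | CC#C | starting material
9 | (2E,6E)-farnesyl bromide, (2E,6E)-1-bromo-3,7,11-trimethyldodeca-2,6,10-triene | CC(C)=CCC/C(C)=C/CC/C(C)=C/CBr | starting material
10 | 1,3-dilithiopropyne | [Li]CC#C[Li] | intermediate
11 | [(5E,9E)-6,10,14-trimethylpentadeca-5,9,13-trien-1-yn-1-yl]lithium | CC(C)=CCC/C(C)=C/CC/C(C)=C/CCC#C[Li] | intermediate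
12 | ethyl (6E,10E)-7,11,15-trimethylhexadeca-6,10,14-trien-2-ynoate | CC(C)=CCC/C(C)=C/CC/C(C)=C/CCC#CC(=O)OCC | intermediate
13 | lithium methyl(vinyl)cuprate from syn addition to 12 (Cu on C2 of the enoate, cis to the new C3 methyl) | CC(C)=CCC/C(C)=C/CC/C(C)=C/CC/C(C)=C(/[Cu-]C)C(=O)OCC.[Li+] | intermediate
14 | ethyl (2E,6E,10E)-2-iodo-3,7,11,15-tetramethylhexadeca-2,6,10,14-tetraenoate | CC(C)=CCC/C(C)=C/CC/C(C)=C/CC/C(C)=C(/I)C(=O)OCC | intermediate
15 | (2E,6E,10E)-2-iodo-3,7,11,15-tetramethylhexadeca-2,6,10,14-tetraen-1-ol | CC(C)=CCC/C(C)=C/CC/C(C)=C/CC/C(C)=C(/I)CO | intermediate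
16 | 9-{2-[(5R,6R)-6-methyl-5-(triethylsilyloxy)-6-[(triethylsilyloxy)methyl]cyclohex-1-en-1-yl]ethyl}-9-borabicyclo[3.3.1]nonane | B1(CCC2=CCC[C@@H](O[Si](CC)(CC)CC)[C@@]2(C)CO[Si](CC)(CC)CC)C3CCCC1CCC3 | intermediate
17 | (2Z,6E,10E)-3,7,11,15-tetramethyl-2-{2-[(5R,6R)-6-methyl-5-(triethylsilyloxy)-6-[(triethylsilyloxy)methyl]cyclohex-1-en-1-yl]ethyl}hexadeca-2,6,10,14-tetraen-1-ol | CC(C)=CCC/C(C)=C/CC/C(C)=C/CC/C(C)=C(/CCC1=CCC[C@@H](O[Si](CC)(CC)CC)[C@@]1(C)CO[Si](CC)(CC)CC)CO | intermediate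
18 | [(2R,3S)-3-methyl-2-{2-[(5R,6R)-6-methyl-5-(triethylsilyloxy)-6-[(triethylsilyloxy)methyl]cyclohex-1-en-1-yl]ethyl}-3-[(3E,7E)-4,8,12-trimethyltrideca-3,7,11-trien-1-yl]oxiran-2-yl]methanol | CC(C)=CCC/C(C)=C/CC/C(C)=C/CC[C@]2(C)O[C@]2(CCC1=CCC[C@@H](O[Si](CC)(CC)CC)[C@@]1(C)CO[Si](CC)(CC)CC)CO | intermediate
19 | 4-methylbenzenesulfonate (tosylate) of 18 | CC(C)=CCC/C(C)=C/CC/C(C)=C/CC[C@]2(C)O[C@]2(CCC1=CCC[C@@H](O[Si](CC)(CC)CC)[C@@]1(C)CO[Si](CC)(CC)CC)COS(=O)(=O)c3ccc(C)cc3 | intermediate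
20 | ring-closed bicycle as C7 carbocation / C10 alkoxy(methyl)dichloroaluminate zwitterion (C6–C11 bond formed, H6 trans to the C11 methyl) | CC(C)=CCC/C(C)=C/CC/C(C)=C/CC[C@@]1(C)[C@@H]2CCC[C@@H](O[Si](CC)(CC)CC)[C@@](C)(CO[Si](CC)(CC)CC)[C+]2CC[C@]1(COS(=O)(=O)c3ccc(C)cc3)O[Al-](C)(Cl)Cl | intermediate
21 | 3-[(1R,2S,3S,6Z)-3-hydroxy-2-methyl-3-(tosyloxymethyl)-6-[1-(triethylsilyloxy)propan-2-ylidene]-2-[(3E,7E)-4,8,12-trimethyltrideca-3,7,11-trien-1-yl]cyclohexyl]propanal | CC(C)=CCC/C(C)=C/CC/C(C)=C/CC[C@@]1(C)[C@H](CCC=O)/C(=C(/C)CO[Si](CC)(CC)CC)CC[C@]1(COS(=O)(=O)c2ccc(C)cc2)O | intermediate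
22 | C10/C27 spiro-epoxide of 23 (C10 oxygen has displaced the tosylate; C3 already reduced to CH2OH) | CC(C)=CCC/C(C)=C/CC/C(C)=C/CC[C@@]1(C)[C@H](CCCO)/C(=C(/C)CO[Si](CC)(CC)CC)CC[C@@]12CO2 | intermediate
23 | 3-[(1R,2S,3S,6Z)-3-hydroxy-2,3-dimethyl-6-[1-(triethylsilyloxy)propan-2-ylidene]-2-[(3E,7E)-4,8,12-trimethyltrideca-3,7,11-trien-1-yl]cyclohexyl]propan-1-ol | CC(C)=CCC/C(C)=C/CC/C(C)=C/CC[C@@]1(C)[C@H](CCCO)/C(=C(/C)CO[Si](CC)(CC)CC)CC[C@]1(C)O | intermediate
24 | 3-[(1R,2S,3S,6Z)-3-hydroxy-6-(1-hydroxypropan-2-ylidene)-2,3-dimethyl-2-[(3E,7E)-4,8,12-trimethyltrideca-3,7,11-trien-1-yl]cyclohexyl]propan-1-ol | CC(C)=CCC/C(C)=C/CC/C(C)=C/CC[C@@]1(C)[C@H](CCCO)/C(=C(/C)CO)CC[C@]1(C)O | intermediate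
25 | iridal, (2Z)-2-[(2R,3S,4S)-4-hydroxy-2-(3-hydroxypropyl)-3,4-dimethyl-3-[(3E,7E)-4,8,12-trimethyltrideca-3,7,11-trienyl]cyclohexylidene]propanal | CC(C)=CCC/C(C)=C/CC/C(C)=C/CC[C@@]1(C)[C@H](CCCO)/C(=C(/C)C=O)CC[C@]1(C)O | target

**Step count and risks**

Total step count: 14. Longest linear sequence: 11 (steps 1–5, then 9–14); steps 6–8 form the side branch.

Steps most likely to fail:

Step 12 (cyclisation/fragmentation cascade). After ring closure the C7 cation can also lose H6 or H8, be trapped by the C10 oxygen as a 7-oxabicyclo[2.2.1]heptane, or shift hydride before the C2–C3 bond breaks. The fallback separates ring closure from ring opening and makes the fragmentation anionic. It sets out from 19: SnCl4 in CH2Cl2 at −78 °C closes the C6–C11 bond and ends the cyclisation by anti capture of chloride, giving the tertiary chloride F1, in which C7–Cl is antiperiplanar to C2–C3. TBAF in THF at 0 °C then frees the C3 alkoxide (and the C1 hydroxyl), which triggers a Wharton–Grob fragmentation to the hydroxy aldehyde F2. F2 is treated under the conditions of step 13 and the route is rejoined at 24.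

Step 9 (B-alkyl Suzuki coupling at a hindered iodide that forms a tetrasubstituted olefin). Transmetalation may be slow and protodeboronation or β-hydride elimination may take over. The fallback changes the nucleophile to zinc and couples at the ester stage. It sets out from 7: hydroboration as before, then NaOMe/I2 converts the borane into the primary iodide F3; zinc dust with LiCl in THF gives the alkylzinc iodide F4; Negishi coupling of F4 with iodo ester 14 (Pd2(dba)3, SPhos, THF) gives the tetrasubstituted enoate F5; DIBAL-H reduction of F5 rejoins the route at 17.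

Step 2 (desymmetrising reduction with the free hydroxymethyl group masked only in situ). Incomplete borate formation, background reduction or retro-aldol loss of formaldehyde would erode ee and dr. The fallback uses an isolated protecting group and borane as reductant. It sets out from 2: TESCl/imidazole gives the silyl ether dione F6; (S)-Me-CBS with BH3·SMe2 at −30 °C gives the hydroxy ketone F7; a second silylation with TESCl rejoins the route at 5.

**Further compounds**

F1 | step 12 | ring-closed tertiary chloride from 19 (C6–C11 bond formed, C7–Cl anti to it, C10–OH, both TES ethers and the tosylate retained) | CC(C)=CCC/C(C)=C/CC/C(C)=C/CC[C@@]1(C)[C@@H]2CCC[C@@H](O[Si](CC)(CC)CC)[C@@](C)(CO[Si](CC)(CC)CC)[C@]2(Cl)CC[C@]1(COS(=O)(=O)c3ccc(C)cc3)O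
F2 | step 12 | 3-[(1R,2S,3S,6Z)-3-hydroxy-6-(1-hydroxypropan-2-ylidene)-2-methyl-3-(tosyloxymethyl)-2-[(3E,7E)-4,8,12-trimethyltrideca-3,7,11-trien-1-yl]cyclohexyl]propanal | CC(C)=CCC/C(C)=C/CC/C(C)=C/CC[C@@]1(C)[C@H](CCC=O)/C(=C(/C)CO)CC[C@]1(COS(=O)(=O)c2ccc(C)cc2)O
F3 | step 9 | triethyl{[(1R,6R)-2-(2-iodoethyl)-1-methyl-6-(triethylsilyloxy)cyclohex-2-en-1-yl]methoxy}silane | ICCC1=CCC[C@@H](O[Si](CC)(CC)CC)[C@@]1(C)CO[Si](CC)(CC)CC
F4 | step 9 | alkylzinc iodide from F3 | I[Zn]CCC1=CCC[C@@H](O[Si](CC)(CC)CC)[C@@]1(C)CO[Si](CC)(CC)CC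
F5 | step 9 | ethyl (2Z,6E,10E)-3,7,11,15-tetramethyl-2-{2-[(5R,6R)-6-methyl-5-(triethylsilyloxy)-6-[(triethylsilyloxy)methyl]cyclohex-1-en-1-yl]ethyl}hexadeca-2,6,10,14-tetraenoate | CC(C)=CCC/C(C)=C/CC/C(C)=C/CC/C(C)=C(/CCC1=CCC[C@@H](O[Si](CC)(CC)CC)[C@@]1(C)CO[Si](CC)(CC)CC)C(=O)OCC
F6 | step 2 | 2-methyl-2-[(triethylsilyloxy)methyl]cyclohexane-1,3-dione | CC1(CO[Si](CC)(CC)CC)C(=O)CCCC1=O
F7 | step 2 | (2R,3R)-3-hydroxy-2-methyl-2-[(triethylsilyloxy)methyl]cyclohexan-1-one | O=C1CCC[C@@H](O)[C@@]1(C)CO[Si](CC)(CC)CC
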